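## The problem

CNP0256908.1 is a γ-butyrolactone (ring atoms O1, C2(=O), C3, C4, C5) with three contiguous stereocentres, all S: C3 (methyl), C4 (carboxylic acid) and C5 (the 14-oxopentadecyl chain). The ring closes easily by 5-exo lactonisation; the difficulty is the 3,4-trans/4,5-cis pattern, which puts the two largest groups (CO2H and the C15 chain) on the same face and is not the thermodynamic arrangement. C4–H is alpha to the carboxyl group and beta to the ring oxygen, so base can epimerise it into the 4,5-trans series or expel the lactone carboxylate (E1cB), most readily when the C4 acyl group is an ester. C3–H is alpha to the lactone carbonyl, but its trans relation to C4 is the favoured one. The methyl ketone lies fourteen carbons from the ring, too far to interact with the stereocentres, yet it is enolisable and electrophilic, so strong bases, hydrides and free organometallics must be kept from it; the unbranched C16 chain with different oxygen functions at its two ends is also not a catalogue building block. Stereocontrol can be relayed from C3 to C4 (allylic strain in a C4 enolate) and from C4 to C5 (closed aldol transition state), so one catalyst-set centre can fix all three. The feature the plan uses: C2, C3, C4 and the carboxyl carbon are the four carbons of a succinic acid in which C3 bears only a methyl group and C4 only the carbinol carbon C5; at the alkene level this is fumaric acid, so the whole ring is a fumarate plus a methyl nucleophile at C3 plus the chain aldehyde at C4, with O1–C2 closing by itself.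

## Retrosynthesis

**10 ⇒ 9.** Cut: the C–OH bond of the C4 carboxyl group, replaced by C–SEt. The acid is carried as the S-ethyl thioester 9 because that thioester is the activating group of the key step and can be hydrolysed with a thiophilic silver salt without hydroxide. A carboxylic ester at C4 would need base, which attacks C4–H. The forward step must leave C4, the lactone and the ketone untouched.

**9 ⇒ 6 + 4 + a methyl nucleophile.** Cuts: O1–C2 (lactone), C4–C5 and C3–CH3, in one operation through enolate 7 and hydroxy ester 8.
- Against the neighbouring cuts: cutting only C4–C5 (aldol of a preformed methylsuccinate) leaves C3 and its relation to C4 to be made beforehand and gives an enolate that can form on either side. Cutting only C3–CH3 (late enolate methylation) needs a strong base in the presence of the ketone and of C4–H.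
- Gain: the triple cut removes the ring and all three stereocentres. 6 is flat, achiral and one step from a commodity monoester; 4 is an unbranched chain.
- Asked of the forward reaction: (a) methyl adds to one enantioface at C3 under catalyst control; (b) enolate 7 relays this to C4 and, through a closed transition state, to C5 in the anti (4,5-cis) sense; (c) the enolate takes the aldehyde of 4 and not its ketone; (d) 8 lactonises without retro-aldol.

**4 ⇒ 3 ⇒ 2 ⇒ 1.** Cuts: the carbinol C–H bonds (4 ⇒ 3), the CH3–C(=O) bond of the ketone (3 ⇒ 2), and the amide C–N bond back to the ring acyl C–O bond of macrolactone 1 (2 ⇒ 1). The C15 musk lactone 1 already holds fourteen methylenes between an acyl carbon and a carbinol carbon, and opening it differentiates the two chain ends without a protecting group. A symmetrical α,ω-diol or diacid would need desymmetrisation, and a cross-metathesis assembly would add steps and a hydrogenation. The forward steps must stop at the ketone and at the aldehyde.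

**6 ⇒ 5 + a thiol.** Cut: the acyl C–S bond. 5 is commercial monoethyl fumarate. The forward step needs S-acylation to outrun conjugate addition of the thiol to the fumarate.

## Roads not taken

Alternative 1: the obvious route. Cut C4–C5 by an auxiliary-controlled aldol and C3–CH3 by a late enolate methylation. Forward key step: anti-selective boron aldol (c-Hex2BOTf, Et3N) of a succinate half-ester bearing a chiral auxiliary with the ketal-protected aldehyde A1, then lactonisation and auxiliary removal to the 4,5-cis acid A2, dianion methylation (LiN(SiMe3)2, MeI) trans to the carboxylate, and ketal hydrolysis. The chosen plan is better because: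
- the auxiliary is stoichiometric, and anti aldols of succinate enolates are less dependable than syn ones;
- the methylation base would enolise the methyl ketone, which forces the ketal (A1 and a final deprotection);
- the stereocentres are set in two separate operations, the second with strong base on a molecule whose C4–H is labile;
- it needs nine to ten steps against six.

Alternative 2: cut the C3–H and C4–H bonds and let C5 equilibrate, i.e. a stereoconvergent hydrogenation of the racemic butenolide A3. Forward key step: C5–H of A3 is vinylogously acidic (its conjugate base is an aromatic 2-furanolate), so with Et3N the enantiomers interconvert while Ru(OAc)2(BINAP)/H2, with the ligand of the appropriate hand for A2, reduces one of them from the face anti to the chain. Ester hydrolysis would give A2, and the methylation of alternative 1 follows. The chosen plan is better because: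
- A3 needs three or four steps from A1;
- the hydrogenation sets only two of the three stereocentres;
- the base that racemises C5 can also move the double bond to the enol-lactone position (C4=C5) or open the ring by E1cB;
- the methylation and ketal problem of alternative 1 remains.

Alternative 3: cut C4–C5 and a transient C–O bond from the aldehyde oxygen to the future carboxyl carbon, i.e. a Paternò–Büchi (2+2) photocycloaddition of 3-methylfuran to aldehyde 4. This dearomatisation turns the furan into C2, C3, C4 and the carboxyl carbon. Forward key step: the exo oxetane A4 already has the 4,5-cis relation, and protonation or hydrogenation of its enol ether from the convex face would place the C3 methyl trans to C4. The chosen plan is better because: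
- there is no practical enantioselective version, so A4 is racemic and would need resolution;
- the two double bonds of 3-methylfuran compete, giving regioisomers;
- both furan α-carbons arrive at the aldehyde oxidation level, so two further oxidations are needed;
- these pass through an acid-labile acetal that tends to re-aromatise to a 3-substituted furan with loss of the C4 stereocentre.

Key step: step 5

Assumption: (R)-1-[(S)-2-(diphenylphosphanyl)ferrocenyl]ethyl(dicyclohexyl)phosphane is taken to be the ligand enantiomer whose copper complex delivers methyl to the face of 6 that gives (3S); if the sense proves opposite for this ester-substituted enethioate, the commercial antipode is used and nothing else changes.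

## Route

Step 1
Reactants: 1 ω-pentadecalactone (oxacyclohexadecan-2-one)
Product: 2 15-hydroxy-N-methoxy-N-methylpentadecanamide
Conditions: MeNH(OMe)·HCl, i-PrMgCl, THF, −20 °C to 0 °C; aq NH4Cl
Reagents that add atoms: N,O-dimethylhydroxylamine hydrochloride, CNOC.Cl
Why: Weinreb aminolysis of a lactone: the chloromagnesium amide made in the flask opens the unstrained macrolactone by acyl substitution, and the magnesium alkoxide and chelated amide do not react further; no stereocentre is involved.

Step 2
Reactants: 2 15-hydroxy-N-methoxy-N-methylpentadecanamide
Product: 3 16-hydroxyhexadecan-2-one
Conditions: MeMgBr (3 equiv), THF, 0 °C to rt; aq NH4Cl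
Reagents that add atoms: methylmagnesium bromide, C[Mg]Br
Why: Weinreb ketone synthesis: the first equivalent deprotonates the alcohol, the next adds to the amide to give a magnesium-chelated tetrahedral intermediate that collapses to the methyl ketone only on work-up, so no tertiary alcohol should form.

Step 3
Reactants: 3 16-hydroxyhexadecan-2-one
Product: 4 15-oxohexadecanal
Conditions: TEMPO (10 mol %), PhI(OAc)2 (1.1 equiv), CH2Cl2, rt
Reagents that add atoms: none
Why: Oxoammonium (TEMPO/PhI(OAc)2) oxidation of a primary alcohol stops at the aldehyde in anhydrous CH2Cl2 and leaves the ketone alone; 4 is used at once to avoid autoxidation and self-aldol.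

Step 4
Reactants: 5 (2E)-4-ethoxy-4-oxobut-2-enoic acid (monoethyl fumarate)
Product: 6 ethyl (2E)-4-(ethylsulfanyl)-4-oxobut-2-enoate
Conditions: EtSH, DCC, DMAP (5 mol %), CH2Cl2, 0 °C
Reagents that add atoms: ethanethiol, CCS
Why: Steglich thioesterification: the activated acyl group of 5 is transferred to sulfur; at 0 °C with only catalytic DMAP, S-acylation should outrun thia-Michael addition, and the E double bond is untouched.

Step 5
Reactants: 6 ethyl (2E)-4-(ethylsulfanyl)-4-oxobut-2-enoate; 4 15-oxohexadecanal
Product: 9 S-ethyl (2S,3S,4S)-4-methyl-5-oxo-2-(14-oxopentadecyl)oxolane-3-carbothioate, via magnesium enolate 7 (not isolated), via hydroxy ester 8 (not isolated)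
Conditions: 6 (1.5 equiv), CuBr·SMe2 (5 mol %), (R)-1-[(S)-2-(diphenylphosphanyl)ferrocenyl]ethyl(dicyclohexyl)phosphane (6 mol %), MeMgBr (1.4 equiv), t-BuOMe, −75 °C; then 4 (1.0 equiv), −75 °C; aq NH4Cl at −75 °C; then TsOH·H2O (10 mol %), CH2Cl2, rt
Reagents that add atoms: methylmagnesium bromide, C[Mg]Br
Why: Closest known reaction type: copper/ferrocenyl-diphosphine-catalysed enantioselective conjugate addition of MeMgBr to an α,β-unsaturated S-ethyl thioester with aldol trapping of the magnesium enolate by an aldehyde; here the enethioate is a fumaric ester thioester, so the aldol alkoxide finds an ester for ring closure. Mechanism: the chiral methylcopper species formed from CuBr·SMe2, the diphosphine and MeMgBr binds the C3=C4 bond of 6 (magnesium on the thioester oxygen), oxidative addition at C3 to a trivalent copper σ-complex and reductive elimination give enolate 7, which adds to the aldehyde of 4 to give 8 after the quench, and TsOH then closes the lactone. The thioester is the stronger acceptor and directs methyl to C3; if the ester directed part of the addition, the same lactone skeleton (as its C4 ethyl ester) would still form, because the four-carbon unit is symmetrical. C3 is set by the catalyst (enantioface selection at the prochiral fumarate carbon, sense as assumed above). C4 is set by C3: 7 should react with C3–H in the enolate plane next to SEt (allylic 1,3-strain) and the aldehyde should come anti to the C3 methyl group with the smaller, electron-withdrawing ester outside, which puts CH3 and the thioester trans on the future ring. C5 is set by C4 through a closed magnesium-bridged chair (Zimmerman–Traxler) of the enolate that has O–Mg trans to C3, with the chain equatorial; this is the anti aldol, which becomes the 4,5-cis lactone. Ring closure is a 5-exo-trig acyl substitution of the C5 hydroxyl on the C2 ethyl ester and changes no stereocentre. Selectivity needed: aldehyde over methyl ketone (secured by the reactivity gap at −75 °C and by making MeMgBr the limiting reagent, so none remains when 4 is added) and kinetic control of the aldol (secured by quenching cold before any retro-aldol).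

Step 6
Reactants: 9 S-ethyl (2S,3S,4S)-4-methyl-5-oxo-2-(14-oxopentadecyl)oxolane-3-carbothioate
Product: 10 (2S,3S,4S)-4-methyl-5-oxo-2-(14-oxopentadecyl)oxolane-3-carboxylic acid (CNP0256908.1)
Conditions: AgNO3 (3 equiv), 2,6-lutidine (3 equiv), THF/H2O (4:1), rt
Reagents that add atoms: water, O
Why: Silver-assisted thioester hydrolysis: AgNO3 binds sulfur, water attacks the activated acyl carbon and AgSEt precipitates; the lutidine-buffered medium is never strongly basic, so C4 should not epimerise and the ring should not open by E1cB, while lactone and ketone are inert to the silver salt.

## Compound list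

1 | ω-pentadecalactone (oxacyclohexadecan-2-one) | O=C1CCCCCCCCCCCCCCO1 | starting material
2 | 15-hydroxy-N-methoxy-N-methylpentadecanamide | CON(C)C(=O)CCCCCCCCCCCCCCO | intermediate
3 | 16-hydroxyhexadecan-2-one | CC(=O)CCCCCCCCCCCCCCO | intermediate
4 | 15-oxohexadecanal | CC(=O)CCCCCCCCCCCCCC=O | intermediate
5 | (2E)-4-ethoxy-4-oxobut-2-enoic acid (monoethyl fumarate) | CCOC(=O)/C=C/C(=O)O | starting material
6 | ethyl (2E)-4-(ethylsulfanyl)-4-oxobut-2-enoate | CCOC(=O)/C=C/C(=O)SCC | intermediate
7 | ethyl (2S,3Z)-4-[(bromomagnesio)oxy]-4-(ethylsulfanyl)-2-methylbut-3-enoate | CCOC(=O)[C@@H](C)/C=C(/O[Mg]Br)SCC | intermediate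
8 | ethyl (2S,3S,4S)-3-[(ethylsulfanyl)carbonyl]-4-hydroxy-2-methyl-18-oxononadecanoate | CC(=O)CCCCCCCCCCCCC[C@H](O)[C@@H](C(=O)SCC)[C@H](C)C(=O)OCC | intermediate
9 | S-ethyl (2S,3S,4S)-4-methyl-5-oxo-2-(14-oxopentadecyl)oxolane-3-carbothioate | CC(=O)CCCCCCCCCCCCC[C@@H]1OC(=O)[C@@H](C)[C@@H]1C(=O)SCC | intermediate
10 | (2S,3S,4S)-4-methyl-5-oxo-2-(14-oxopentadecyl)oxolane-3-carboxylic acid (CNP0256908.1) | CC(=O)CCCCCCCCCCCCC[C@@H]1OC(=O)[C@@H](C)[C@@H]1C(=O)O | target

## Step count and least certain steps

Total steps: 6. Longest linear sequence: 5 steps (1 → 2 → 3 → 4 → 9 → 10); 6 is made in one step from 5.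

**Step 5 (key step).** What may go wrong:
- (a) erosion of enantioface selection, because the C3 ester makes 6 much more electrophilic than a β-alkyl enethioate and may allow uncatalysed addition or a second binding mode;
- (b) loss of the C3-to-C4 or C4-to-C5 relay through a mixed enolate geometry, or retro-aldol equilibration before the quench, leaking into the 4,5-trans lactone;
- (c) attack of residual Grignard reagent or of the enolate at the ketone.

Fallback (stepwise, with a boron enolate of defined geometry): set out from 6, run the copper-catalysed methyl addition alone and isolate ethyl (2S)-4-(ethylsulfanyl)-2-methyl-4-oxobutanoate F1. Enolise its thioester with c-Hex2BOTf/Et3N in CH2Cl2 at −78 °C, the conditions of the boron-mediated anti aldol, to give ethyl (2S,3Z)-4-[(dicyclohexylboranyl)oxy]-4-(ethylsulfanyl)-2-methylbut-3-enoate F2. Add 4, work up oxidatively at pH 7 to hydroxy ester 8 and lactonise with TsOH to come back at 9.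

**Step 6.** What may go wrong: incomplete hydrolysis of the hindered thioester, or epimerisation at C4 if the reaction has to be forced. Fallback (reduction then oxidation in place of hydrolysis): set out from 9 and reduce the thioester with Et3SiH and Pd/C (Fukuyama reduction) to (2S,3S,4S)-4-methyl-5-oxo-2-(14-oxopentadecyl)oxolane-3-carbaldehyde F3. Oxidise it at once with NaClO2/NaH2PO4/2-methylbut-2-ene (Pinnick oxidation) to come back at 10.

**Step 4.** What may go wrong: conjugate addition of the thiol to the electron-poor double bond under DMAP catalysis, competing with S-acylation. Fallback (no free thiol and no base): set out from 5 and convert it with SOCl2 into ethyl (2E)-4-chloro-4-oxobut-2-enoate F4. Treat this acid chloride with Me3SiSEt in CH2Cl2, which transfers the ethylsulfanyl group with loss of Me3SiCl, to come back at 6.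

## Further compounds

F1 | step 5 | ethyl (2S)-4-(ethylsulfanyl)-2-methyl-4-oxobutanoate | CCOC(=O)[C@@H](C)CC(=O)SCC
F2 | step 5 | ethyl (2S,3Z)-4-[(dicyclohexylboranyl)oxy]-4-(ethylsulfanyl)-2-methylbut-3-enoate | CCOC(=O)[C@@H](C)/C=C(/OB(C1CCCCC1)C1CCCCC1)SCC
F3 | step 6 | (2S,3S,4S)-4-methyl-5-oxo-2-(14-oxopentadecyl)oxolane-3-carbaldehyde | CC(=O)CCCCCCCCCCCCC[C@@H]1OC(=O)[C@@H](C)[C@@H]1C=O
F4 | step 4 | ethyl (2E)-4-chloro-4-oxobut-2-enoate | CCOC(=O)/C=C/C(Cl)=O
A1 | alternative 1 | 14-(2-methyl-1,3-dioxolan-2-yl)tetradecanal | CC1(CCCCCCCCCCCCCC=O)OCCO1
A2 | alternative 1 | (2S,3S)-2-[13-(2-methyl-1,3-dioxolan-2-yl)tridecyl]-5-oxooxolane-3-carboxylic acid | CC1(CCCCCCCCCCCCC[C@@H]2OC(=O)C[C@@H]2C(=O)O)OCCO1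
A3 | alternative 2 | ethyl 2-[13-(2-methyl-1,3-dioxolan-2-yl)tridecyl]-5-oxo-2,5-dihydrofuran-3-carboxylate (racemic) | CCOC(=O)C1=CC(=O)OC1CCCCCCCCCCCCCC2(C)OCCO2
A4 | alternative 3 | 15-[(1S,5S,6S)-4-methyl-2,7-dioxabicyclo[3.2.0]hept-3-en-6-yl]pentadecan-2-one (racemic, exo; one enantiomer drawn) | CC(=O)CCCCCCCCCCCCC[C@@H]1O[C@H]2OC=C(C)[C@@H]12
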